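## Plan

- Numbering (furo[3,4-c]furan): C-1 (CH2), O-2, C-3 (ArCH), C-3a (C–OH), C-4 (CH2), O-5, C-6 (ArCH), C-6a (CH). Ring A = C-3a/C-4/O-5/C-6/C-6a, ring B = C-1/O-2/C-3/C-3a/C-6a.
- Enabling feature: C-3 is an acetal-level carbon (bonded to O-2 and aryl) next to the tertiary carbinol C-3a at the cis ring fusion, with aryl and OH cis on the convex face. This O-2–C-3(Ar)–C-3a(OH) unit is what syn opening of a 3,3a-oxirane by an aryl–metal delivers, so the first cut is aryl–C-3 (with O–C-3a), back to a C-3=C-3a enol ether and an aryl bromide.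
- Further cuts: enol ether ⇒ lactol ⇒ vinyl + CH2OH (ring B); O-5–C-6 (ring A, benzylic cation capture); C-6–C-6a (aldol); vinyl–C bond (conjugate addition to a butenolide).
- Forward: a temporary butyrolactone ring carries the chain; aldol and reduction give a triol; ring A closes first; cleavage of the vinyl group closes ring B as a lactol; dehydration gives the enol ether; a temporary oxirane and aryl transfer join the second aryl fragment; desilylation ends the route.
- Stereochemistry: one centre is set by Rh/(R)-BINAP catalysis (lactone C-4, the future C-3a). It relays to C-6a (trans aldol) and C-6 (trans ring closure) and is then erased in the enol ether. C-3a and C-3 are re-set in the key step from C-6a (cis fusion, convex-face oxygen transfer) and by internal aryl delivery.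

Key step: step 9

Assumption: Rh/(R)-BINAP is taken to add the vinyl group to furan-2(5H)-one with the same facial sense as in the established additions to cyclic enones and six-membered unsaturated lactones, which corresponds to the (R)-configured vinyl lactone.

Abbreviation: Ar = 3-methoxy-4-(triisopropylsilyloxy)phenyl. Bicyclic compounds are numbered as the target.

## Route

Step 1
Reactants: 1 furan-2(5H)-one; 2 potassium vinyltrifluoroborate
Product: 3 (R)-4-vinyldihydrofuran-2(3H)-one
Conditions: [Rh(cod)2]BF4 (3 mol %), (R)-BINAP (3.3 mol %), toluene/H2O 10:1, 100 °C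
Reagents that add atoms: none
Why: Rhodium/BINAP-catalysed asymmetric 1,4-addition of an alkenylboron reagent to a cyclic unsaturated ester (Hayashi–Miyaura reaction), in which the vinyl–rhodium species inserts the butenolide C=C on the face fixed by the ligand and water protonates the oxa-allyl rhodium, should set the single catalyst-derived stereocentre.

Step 2
Reactants: 4 vanillin
Product: 5 3-methoxy-4-(triisopropylsilyloxy)benzaldehyde
Conditions: TIPSCl (1.2 equiv), imidazole (2.5 equiv), DMF, rt
Reagents that add atoms: chlorotriisopropylsilane, CC(C)[Si](Cl)(C(C)C)C(C)C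
Why: Standard silylation of a phenol; the bulky aryl silyl ether should survive the enolate, hydride, acid, oxidant and organometallic steps and is removed by fluoride at the end.

Step 3
Reactants: 3 (R)-4-vinyldihydrofuran-2(3H)-one; 5 3-methoxy-4-(triisopropylsilyloxy)benzaldehyde
Product: 6 (3R,4S)-3-[hydroxy(Ar)methyl]-4-vinyldihydrofuran-2(3H)-one (3,4-trans; carbinol epimers)
Conditions: LiN(i-Pr)2 (1.1 equiv), THF, −78 °C; then 5, −78 °C; aq. NH4Cl at −78 °C
Reagents that add atoms: none
Why: Aldol addition of the lactone lithium enolate should occur anti to the 4-vinyl group and so set the future C-6a by 1,2-induction, while the carbinol centre forms as a mixture that converges in step 5.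

Step 4
Reactants: 6 (3R,4S)-3-[hydroxy(Ar)methyl]-4-vinyldihydrofuran-2(3H)-one
Product: 7 (2S,3S)-2-[hydroxy(Ar)methyl]-3-vinylbutane-1,4-diol (carbinol epimers)
Conditions: LiBH4 (2.5 equiv), THF, 0 °C → rt; aq. NH4Cl
Reagents that add atoms: none
Why: Hydride reduction of the lactone to the 1,4-diol opens the temporary lactone ring without touching the alkene, the aryl silyl ether or any stereocentre.

Step 5
Reactants: 7 (2S,3S)-2-[hydroxy(Ar)methyl]-3-vinylbutane-1,4-diol
Product: 8 [(2R,3S,4S)-2-Ar-4-vinyltetrahydrofuran-3-yl]methanol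
Conditions: CSA (10 mol %), CH2Cl2, 0 °C → rt
Reagents that add atoms: none
Why: Acid-catalysed cycloetherification through the p-silyloxy-stabilised benzylic cation (SN1), captured by the only hydroxyl that can close a five-membered ring, should take both carbinol epimers to the tetrahydrofuran with the aryl group trans to the neighbouring CH2OH, which closes ring A and sets C-6.

Step 6
Reactants: 8 [(2R,3S,4S)-2-Ar-4-vinyltetrahydrofuran-3-yl]methanol
Product: 10 (3aS,6R,6aS)-6-Ar-tetrahydro-1H,3H-furo[3,4-c]furan-3-ol (lactol; anomer mixture), via hydroxy aldehyde 9 (not isolated)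
Conditions: OsO4 (2 mol %), NaIO4 (4 equiv), 2,6-lutidine (2 equiv), dioxane/H2O 3:1, rt
Reagents that add atoms: osmium tetroxide, O=[Os](=O)(=O)=O (catalytic oxygen carrier); sodium periodate, [Na+].[O-]I(=O)(=O)=O (terminal oxidant)
Why: Lemieux–Johnson oxidation cleaves the terminal alkene to the aldehyde, which the cis hydroxymethyl group should trap at once as the five-membered lactol, closing ring B.

Step 7
Reactants: 10 (3aS,6R,6aS)-6-Ar-tetrahydro-1H,3H-furo[3,4-c]furan-3-ol
Product: 12 (6R,6aS)-6-Ar-6,6a-dihydro-1H,4H-furo[3,4-c]furan (C-3=C-3a enol ether), via anomeric mesylate 11 (not isolated)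
Conditions: MsCl (1.5 equiv), Et3N (6 equiv), CH2Cl2, −40 → 40 °C; chromatography on Et3N-deactivated silica
Reagents that add atoms: none
Why: Mesylation of the lactol hydroxyl and amine-mediated elimination through the oxocarbenium ion (the glycal synthesis from 2-deoxy lactols) should remove the only β-hydrogen, H-3a, and give the ring-fusion enol ether, erasing the catalyst-set centre after it has done its relay.

Step 8
Reactants: 13 4-bromo-2-methoxyphenol
Product: 14 (4-bromo-2-methoxyphenoxy)triisopropylsilane
Conditions: TIPSCl (1.2 equiv), imidazole (2.5 equiv), DMF, rt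
Reagents that add atoms: chlorotriisopropylsilane, CC(C)[Si](Cl)(C(C)C)C(C)C
Why: Standard phenol silylation as in step 2; the bromine sits para to the oxygen, so the later aryl–metal carbon is the one required in the target.

Step 9
Reactants: 12 (6R,6aS)-6-Ar-6,6a-dihydro-1H,4H-furo[3,4-c]furan; 14 (4-bromo-2-methoxyphenoxy)triisopropylsilane
Product: 18 (3S,3aR,6R,6aS)-3,6-bis-Ar-tetrahydro-1H,3H-furo[3,4-c]furan-3a-ol (bis-TIPS ether of the target), via oxirane 15 (not isolated), via aryllithium 16 (not isolated), via triarylalane 17 (not isolated)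
Conditions: (a) 12, DMDO (1.1 equiv), acetone/CH2Cl2, −78 → 0 °C, then evaporation; (b) separately 14 (4.5 equiv), n-BuLi (4.5 equiv), THF, −78 °C, then AlCl3 (1.5 equiv), −78 → 0 °C; (c) 15 in CH2Cl2 added to 17 at −78 °C, → 0 °C; aq. KNaC4H4O6
Reagents that add atoms: dimethyldioxirane, CC1(C)OO1
Why: Dimethyldioxirane transfers one oxygen atom to the electron-rich C-3=C-3a enol ether in a concerted spiro transition state on the convex face (the face of H-6a), the only face that leads to a cis-fused dioxabicyclo[3.3.0]octane, so the temporary oxirane ring of 15 closes by a one-step [2+1] oxygen transfer and fixes C-3a. The Lewis-acidic triarylalane 17 then binds the oxirane oxygen, the C-3–O bond ionises to an oxocarbenium ion stabilised by O-2 and paired with the aluminate on O-3a, and one aryl group passes from aluminium to C-3 within this ion pair on the face of the departing oxygen (syn opening), forming the aryl–C-3 bond. The closest known reaction type is the 1,2-cis C-arylation of glycal epoxides (1,2-anhydro sugars) with triarylaluminium or arylzinc reagents. C-3 is thus set by internal delivery from the O-3a aluminate, which here coincides with attack on the convex face of the bicycle, so both controls place the aryl group cis to the 3a-oxygen and exo. The step needs opening at C-3 rather than at C-3a (secured by the ring oxygen O-2, which stabilises positive charge only at C-3) and syn rather than anti opening (secured by the oxophilic, weakly nucleophilic aluminium reagent bound to the oxirane oxygen, where cuprates or Grignard reagents would open anti).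

Step 10
Reactants: 18 (3S,3aR,6R,6aS)-3,6-bis-Ar-tetrahydro-1H,3H-furo[3,4-c]furan-3a-ol
Product: 19 (3S,3aR,6R,6aS)-3,6-bis(4-hydroxy-3-methoxyphenyl)tetrahydro-1H,3H-furo[3,4-c]furan-3a-ol (target)
Conditions: Bu4NF (2.5 equiv), AcOH (2.5 equiv), THF, 0 °C
Reagents that add atoms: none
Why: Fluoride-mediated cleavage of the two aryl silyl ethers, buffered with acetic acid so that the phenols stay protonated and no quinone methide forms, should leave the tertiary alcohol and the benzylic ethers untouched.

## Compound list

1 | furan-2(5H)-one | O=C1OCC=C1 | starting material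
2 | potassium vinyltrifluoroborate | [K+].C=C[B-](F)(F)F | starting material
3 | (R)-4-vinyldihydrofuran-2(3H)-one | O=C1OC[C@@H](C=C)C1 | intermediate
4 | vanillin (4-hydroxy-3-methoxybenzaldehyde) | COc1cc(C=O)ccc1O | starting material
5 | 3-methoxy-4-(triisopropylsilyloxy)benzaldehyde | COc1cc(C=O)ccc1O[Si](C(C)C)(C(C)C)C(C)C | intermediate
6 | (3R,4S)-3-{hydroxy[3-methoxy-4-(triisopropylsilyloxy)phenyl]methyl}-4-vinyldihydrofuran-2(3H)-one, carbinol epimers | O=C1OC[C@@H](C=C)[C@@H]1C(O)c1ccc(O[Si](C(C)C)(C(C)C)C(C)C)c(OC)c1 | intermediate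
7 | (2S,3S)-2-{hydroxy[3-methoxy-4-(triisopropylsilyloxy)phenyl]methyl}-3-vinylbutane-1,4-diol, carbinol epimers | COc1cc(C(O)[C@H](CO)[C@H](C=C)CO)ccc1O[Si](C(C)C)(C(C)C)C(C)C | intermediate
8 | {(2R,3S,4S)-2-[3-methoxy-4-(triisopropylsilyloxy)phenyl]-4-vinyltetrahydrofuran-3-yl}methanol | COc1cc([C@@H]2OC[C@@H](C=C)[C@H]2CO)ccc1O[Si](C(C)C)(C(C)C)C(C)C | intermediate
9 | (3S,4S,5R)-4-(hydroxymethyl)-5-[3-methoxy-4-(triisopropylsilyloxy)phenyl]tetrahydrofuran-3-carbaldehyde (not isolated) | COc1cc([C@@H]2OC[C@@H](C=O)[C@H]2CO)ccc1O[Si](C(C)C)(C(C)C)C(C)C | intermediate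
10 | (3aS,6R,6aS)-6-[3-methoxy-4-(triisopropylsilyloxy)phenyl]tetrahydro-1H,3H-furo[3,4-c]furan-3-ol, anomer mixture | COc1cc([C@@H]2OC[C@H]3C(O)OC[C@@H]23)ccc1O[Si](C(C)C)(C(C)C)C(C)C | intermediate
11 | (3aS,6R,6aS)-6-[3-methoxy-4-(triisopropylsilyloxy)phenyl]tetrahydro-1H,3H-furo[3,4-c]furan-3-yl methanesulfonate (not isolated) | COc1cc([C@@H]2OC[C@H]3C(OS(C)(=O)=O)OC[C@@H]23)ccc1O[Si](C(C)C)(C(C)C)C(C)C | intermediate
12 | (6R,6aS)-6-[3-methoxy-4-(triisopropylsilyloxy)phenyl]-6,6a-dihydro-1H,4H-furo[3,4-c]furan | COc1cc([C@@H]2OCC3=COC[C@@H]23)ccc1O[Si](C(C)C)(C(C)C)C(C)C | intermediate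
13 | 4-bromo-2-methoxyphenol | COc1cc(Br)ccc1O | starting material
14 | (4-bromo-2-methoxyphenoxy)triisopropylsilane | COc1cc(Br)ccc1O[Si](C(C)C)(C(C)C)C(C)C | intermediate
15 | (3S,3aR,6R,6aS)-3,3a-epoxy-6-[3-methoxy-4-(triisopropylsilyloxy)phenyl]tetrahydro-1H,3H-furo[3,4-c]furan, oxirane on the face of H-6a (not isolated) | COc1cc([C@@H]2OC[C@@]3(O4)[C@H]4OC[C@@H]23)ccc1O[Si](C(C)C)(C(C)C)C(C)C | intermediate
16 | [3-methoxy-4-(triisopropylsilyloxy)phenyl]lithium (not isolated) | COc1cc([Li])ccc1O[Si](C(C)C)(C(C)C)C(C)C | intermediate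
17 | tris[3-methoxy-4-(triisopropylsilyloxy)phenyl]alane (not isolated) | COc1cc([Al](c2ccc(O[Si](C(C)C)(C(C)C)C(C)C)c(OC)c2)c2ccc(O[Si](C(C)C)(C(C)C)C(C)C)c(OC)c2)ccc1O[Si](C(C)C)(C(C)C)C(C)C | intermediate
18 | (3S,3aR,6R,6aS)-3,6-bis[3-methoxy-4-(triisopropylsilyloxy)phenyl]tetrahydro-1H,3H-furo[3,4-c]furan-3a-ol | COc1cc([C@@H]2OC[C@@]3(O)[C@H](c4ccc(O[Si](C(C)C)(C(C)C)C(C)C)c(OC)c4)OC[C@@H]23)ccc1O[Si](C(C)C)(C(C)C)C(C)C | intermediate
19 | (3S,3aR,6R,6aS)-3,6-bis(4-hydroxy-3-methoxyphenyl)tetrahydro-1H,3H-furo[3,4-c]furan-3a-ol | COc1cc([C@@H]2OC[C@@]3(O)[C@H](c4ccc(O)c(OC)c4)OC[C@@H]23)ccc1O | target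

## Step count and risks

Total: 10 steps. Longest linear sequence: 8 steps (1, 3, 4, 5, 6, 7, 9, 10).

Steps most likely to fail:

1. Step 9 (key step). What may go wrong: the ionised oxirane may undergo a pinacol-type shift or hydrolysis before aryl transfer, the opening may go anti, or the Lewis acid may epimerise the benzylic C-6 centre. The fallback sets out from 12 and returns at 18. Dihydroxylation of 12 with OsO4 (cat.) and N-methylmorpholine N-oxide on the convex face should give the 3,3a-diol lactol F1. Excess aryllithium 16 (THF, −78 → 0 °C) should add to its open hydroxy-aldehyde form and give the triol F2 as carbinol epimers. CSA-catalysed cyclodehydration through the benzylic cation, captured by the C-1 hydroxyl, should then close ring B with the aryl group exo and give 18. In this variant the aryl–C-3 bond is made by 1,2-addition to a carbonyl group and C-3 is set in the ring closure.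

2. Step 7. What may go wrong: the elimination may stall (the anomeric mesylate or chloride reverting to the lactol on work-up), or the strained enol ether may hydrate or oligomerise during isolation. The fallback sets out from 10, returns at 18 and avoids any enol ether. Oxidation of 10 with PhI(OAc)2 and TEMPO (cat.) should give the lactone F3. Enolisation with KN(SiMe3)2 at −78 °C and hydroxylation with 2-(phenylsulfonyl)-3-phenyloxaziridine on the convex face should give the hydroxy lactone F4. Reduction with i-Bu2AlH (CH2Cl2, −78 °C) should give the diol lactol F1, which is carried on with aryllithium 16 and acid cyclisation through the triol F2 to 18 as above.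

3. Step 1. What may go wrong: slow insertion into the weakly reactive butenolide, protodeboronation of the vinyl donor, or insufficient enantioselectivity. The fallback sets out from 1, returns at 3 and uses resolution instead of catalysis. Copper-catalysed conjugate addition of CH2=CHMgBr (CuBr·SMe2 cat., THF, −78 °C) should give the racemic lactone F5. AlMe3-mediated aminolysis with (R)-1-phenylethylamine should give two diastereomeric hydroxy amides, from which the (3R,1'R)-hydroxy amide F6 is separated by crystallisation or chromatography. Aqueous H2SO4/dioxane at reflux should relactonise F6 to 3.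

Further compounds
F1 | step 9 | (3aR,6R,6aS)-6-[3-methoxy-4-(triisopropylsilyloxy)phenyl]tetrahydro-1H,3H-furo[3,4-c]furan-3,3a-diol, C-3 anomers | COc1cc([C@@H]2OC[C@@]3(O)C(O)OC[C@@H]23)ccc1O[Si](C(C)C)(C(C)C)C(C)C
F2 | step 9 | (3R,4S,5R)-4-(hydroxymethyl)-3-{hydroxy[3-methoxy-4-(triisopropylsilyloxy)phenyl]methyl}-5-[3-methoxy-4-(triisopropylsilyloxy)phenyl]tetrahydrofuran-3-ol, carbinol epimers | COc1cc([C@@H]2OC[C@@](O)(C(O)c3ccc(O[Si](C(C)C)(C(C)C)C(C)C)c(OC)c3)[C@H]2CO)ccc1O[Si](C(C)C)(C(C)C)C(C)C
F3 | step 7 | (3aS,6R,6aS)-6-[3-methoxy-4-(triisopropylsilyloxy)phenyl]-3a,4,6,6a-tetrahydro-1H-furo[3,4-c]furan-3-one | COc1cc([C@@H]2OC[C@H]3C(=O)OC[C@@H]23)ccc1O[Si](C(C)C)(C(C)C)C(C)C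
F4 | step 7 | (3aR,6R,6aS)-3a-hydroxy-6-[3-methoxy-4-(triisopropylsilyloxy)phenyl]-3a,4,6,6a-tetrahydro-1H-furo[3,4-c]furan-3-one | COc1cc([C@@H]2OC[C@@]3(O)C(=O)OC[C@@H]23)ccc1O[Si](C(C)C)(C(C)C)C(C)C
F5 | step 1 | racemic 4-vinyldihydrofuran-2(3H)-one | O=C1OCC(C=C)C1
F6 | step 1 | (3R)-3-(hydroxymethyl)-N-[(1R)-1-phenylethyl]pent-4-enamide | OC[C@@H](C=C)CC(=O)N[C@H](C)c1ccccc1
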